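What stands in this flask at 80 min?

- concentration of substrate at 80 min, in M
- concentration of open intermediate at 80 min, in M
- concentration of target at 80 min, in M
- concentration of second intermediate at 80 min, in M

all flasks: substrate 0.13 M (fed, over 5.0 min); fresh partner 0.123 M
- dusk: coupling partner 0.26 M; the very flask that is asked about, followed so far
- flask: coupling partner 0.260 M; time 80 min

dusk run (percent of the substrate charged)

| time / min | substrate / % | open intermediate / % | target / % |
|---|---|---|---|
| 0.667 | 13.7 | 0.5 | 0 |
| 2.00 | 39.5 | 0.9 | 0 |
| 3.00 | 59.9 | 0.9 | 0 |
| 5.00 | 98.9 | 1.4 | 0 |
| 8.00 | 96.1 | 3.8 | 0 |
| 10.0 | 93.9 | 5.2 | 0 |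

(standard deviation of a reading: 0.5 percentage points)

- the earlier runs were read with a standard deviation of 0.5 percentage points
- percentages count the whole charge, also what has not yet gone in

The dusk readings show neither partner, so I assume something they cannot test: coupling partner pairs one to one with fresh partner quickly, and with substrate slowly. The useful quantity is then the spare coupling partner, meaning what remains for substrate after fresh partner, the limiting reagent of that pairing, has taken its share, as a fraction of the substrate charge. I keep the books in that fraction.

coupling partner charged: 2.00
to fresh partner, becoming second intermediate: 0.946
spare for substrate: 1.05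

After the feed, substrate loss and open-intermediate gain, averaged between 5.00 min and 10.0 min, read as a pseudo-first-order constant of 0.00913 min⁻¹. This is a reading from few points, with scatter 0.5 percentage points. Its time constant, 110 min, is not long against the remaining 75.0 min, and the spare shrinks as substrate uses it, so I iterate on the mean spare, as a share of the starting spare.

first round, share held at 1: substrate 0.499 of its charge
next round, share 0.762: substrate 0.587 of its charge
once more, share 0.804: substrate 0.570 of its charge

The books close with 0.624 of coupling partner left. I commit to substrate at 0.570 of its charge, with the lost 0.430 mostly as open intermediate, since substrate and open intermediate still summed to 99.1% at 10.0 min.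

The forecast gives 0.066 M, 0.04 M, 0.009 M and 0.015 M for substrate, open intermediate, target and second intermediate, reading the step as “bimolecular with fresh partner”, where I use coupling partner.

The flask gives 0.0865 M, 0.0370 M, 0.00653 M and 0.0595 M, so substrate stands at 0.665 of its charge against my 0.570.

    open intermediate + second intermediate ⇌ target (K = 6.80 M⁻¹, k = 0.0640 M⁻¹ min⁻¹)
    second intermediate → side product (k = 0.00840 min⁻¹)
    coupling partner + fresh partner → second intermediate (k = 1.80 M⁻¹ min⁻¹)
    substrate + coupling partner → open intermediate (k = 0.0460 M⁻¹ min⁻¹)

At 1.72 min, fresh partner uses coupling partner 54 times as fast as substrate does. Taking the substrate turned over, 0.335 of its charge, from the spare leaves coupling partner at 0.719 of the substrate charge in this flask.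

In the neighbour with 0.49 M of fresh partner, the spare is −1.77, below zero, so I expect substrate to stay nearly untouched. Computed, that neighbour holds substrate at 99.3%, coupling partner at 0% and fresh partner at 47.1% of its own charge.

The earlier runs and the new flask are calculated from invented constants; noise was put on by code.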